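**Retrosynthetic overview**
- Target ⇐ hydrolysis of an O-methyl enol ether / bis-silyl ether; the endo C7–prenyl group ⇐ H-atom transfer to the exo face of a C7 radical (from a tertiary nitro group) ⇐ palladium-catalysed prenylation of a C7 nitronate.
- Bicyclo[3.3.1] core ⇐ one-flask enantioselective dearomative (3+3) annulation of a fully substituted 2-aroylphenol with a C6–C7(NO2)–C8Me2 bis-electrophile: C5–C6 by catalytic asymmetric ortho-Michael addition (breaks aromaticity, sets C5), then C1–C8 by intramolecular Michael addition.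
- The phenol has one free OH, ortho to the geranyl carbon and to the aroyl carbon, and two OMe groups flanking the prenyl carbon; this pattern decides which carbon bonds to CH2 and which to CMe2. It comes from 3,5-dimethoxyphenol by ortho-geranylation, ortho-aroylation and para-prenylation.
- Side pieces: silyl-protected protocatechuoyl chloride ⇐ 3,4-dihydroxybenzoic acid; nitro carbonate ⇐ 2-nitroethanol + acetone.
- Ring order: the phloroglucinol ring becomes the trione ring (C1–C5, C9); carbocyclic ring B (C1, C5–C9) closes in the key step.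

Assumption: core locants are C1 = prenyl bridgehead, C2–C4 = enolised dione bridge (C3 aroyl), C5 = geranyl bridgehead, C6 = CH2, C7 = CH-prenyl, C8 = CMe2, C9 = bridging ketone, and endo = on the side of the C2–C4 bridge; the target is 1S,5S,7S in these locants (7-endo prenyl), and the (1R,2R) thiourea is taken to give the S centre at C5 (its mirror image is used if the sense is opposite).

**Step 1**
Reactants: 1 3,5-dimethoxyphenol; 2 geranyl bromide ((2E)-1-bromo-3,7-dimethylocta-2,6-diene)
Product: 3 2-[(2E)-3,7-dimethylocta-2,6-dien-1-yl]-3,5-dimethoxyphenol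
Conditions: NaH (1.05 equiv), toluene, 0 °C; then 2, rt, 16 h
Reagents that add atoms: none
Why: C-alkylation of the sodium phenoxide contact ion pair in a non-polar solvent (ortho-selective phenoxide C-allylation, SN2 with retention of the E-alkene) puts geranyl on one of the two equivalent ortho carbons; the O-ether and the para isomer are separable minor products.

**Step 2**
Reactants: 4 3,4-dihydroxybenzoic acid
Product: 5 tert-butyldimethylsilyl 3,4-bis(tert-butyldimethylsilyloxy)benzoate
Conditions: TBSCl (3.3 equiv), imidazole (6 equiv), DMF, rt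
Reagents that add atoms: tert-butyldimethylsilyl chloride (TBSCl), CC(C)(C)[Si](C)(C)Cl
Why: exhaustive silylation (silyl ether and silyl ester formation) masks the catechol and prepares the acid for neutral activation.

**Step 3**
Reactants: 5 tert-butyldimethylsilyl 3,4-bis(tert-butyldimethylsilyloxy)benzoate
Product: 6 3,4-bis(tert-butyldimethylsilyloxy)benzoyl chloride
Conditions: (COCl)2 (1.2 equiv), DMF (cat.), CH2Cl2, 0 °C → rt
Reagents that add atoms: oxalyl chloride, O=C(Cl)C(Cl)=O
Why: silyl esters are converted directly into acid chlorides by the Vilsmeier reagent from oxalyl chloride/DMF under neutral conditions, so the aryl silyl ethers survive.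

**Step 4**
Reactants: 3 2-geranyl-3,5-dimethoxyphenol; 6 3,4-bis(tert-butyldimethylsilyloxy)benzoyl chloride
Product: 7 [3,4-bis(tert-butyldimethylsilyloxy)phenyl](3-geranyl-2-hydroxy-4,6-dimethoxyphenyl)methanone
Conditions: EtMgBr (1.0 equiv), Et2O/toluene, 0 °C; then 6, toluene, rt → 50 °C
Reagents that add atoms: none
Why: the bromomagnesium phenoxide is C-acylated through a magnesium chelate only ortho to oxygen (chelation-controlled Friedel–Crafts-type ortho-acylation), i.e. at the single free ortho carbon, without any acid that could cyclise the geranyl chain.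

**Step 5**
Reactants: 7 the ketone from step 4; 8 3-methylbut-2-en-1-ol (prenol)
Product: 9 [3,4-bis(tert-butyldimethylsilyloxy)phenyl][3-geranyl-2-hydroxy-4,6-dimethoxy-5-(3-methylbut-2-en-1-yl)phenyl]methanone
Conditions: Pd(OAc)2 (5 mol%), PPh3 (20 mol%), Ti(OiPr)4 (25 mol%), 8 (1.1 equiv), 4 Å molecular sieves, toluene, 50 °C
Reagents that add atoms: none
Why: Tsuji–Trost C-allylation of the phenol by the π-prenyl palladium complex formed from prenol can only end at the last free ring carbon (para to OH, between the two OMe groups) and occurs at the CH2 terminus; O-allyl ethers re-ionise under the zerovalent palladium catalyst.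

**Step 6**
Reactants: 10 2-nitroethanol; 11 acetone
Product: 12 3-methyl-2-nitrobutane-1,3-diol (racemic)
Conditions: 1,1,3,3-tetramethylguanidine (10 mol%), acetone as solvent, 0 °C → rt
Reagents that add atoms: none
Why: Henry (nitroaldol) addition of the nitronate to acetone, driven by acetone as solvent, assembles C6–C7(NO2)–C8Me2 in one operation; the stereocentre is destroyed later.

**Step 7**
Reactants: 12 3-methyl-2-nitrobutane-1,3-diol
Product: 13 3-hydroxy-3-methyl-2-nitrobutyl methyl carbonate (racemic)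
Conditions: ClCO2Me (1.05 equiv), pyridine (1.2 equiv), CH2Cl2, −20 °C
Reagents that add atoms: methyl chloroformate, COC(=O)Cl
Why: chemoselective acylation of the primary alcohol (the tertiary one is inert) gives a β-nitro carbonate that releases a nitroalkene by E1cB elimination under mild base without forming an acid.

**Step 8 (key step)**
Reactants: 9 the pentasubstituted 2-aroylphenol; 13 3-hydroxy-3-methyl-2-nitrobutyl methyl carbonate
Product: 17 7-nitro bicyclic O2-methyl enol ether (C1/C5 set; C7 epimers), via nitro-alcohol dienone 14 (not isolated), via trifluoroacetate ester 15 (not isolated), via nitroalkene dienone 16 (not isolated)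
Conditions: 1-[3,5-bis(trifluoromethyl)phenyl]-3-[(1R,2R)-2-(dimethylamino)cyclohexyl]thiourea (10 mol%), 13 (1.5 equiv), toluene, 0 °C, 48 h; then Et3N (4 equiv), (CF3CO)2O (1.5 equiv), 0 → 60 °C; aq. NH4Cl
Reagents that add atoms: none
Why: Proposed new method: the catalyst amine eliminates methyl carbonate from 13 (E1cB) to give 2-methyl-3-nitrobut-3-en-2-ol, which the thiourea binds through its nitro group while the ammonium ion pairs with the chelated phenolate of 9, so the ortho carbon carrying geranyl adds to the CH2 terminus from one face (enantioselective dearomative Michael addition; sets C5 and fixes C5–CH2, the para carbon being flanked by two OMe groups and remote from the ion pair); trifluoroacetylation/E1cB then gives tetrasubstituted nitroalkene 16, whose CMe2 carbon is attacked intramolecularly by the electron-rich enol-ether carbon C1 on the face already holding the tether (so C1 follows C5), and triethylamine removes the methyl group of the resulting oxocarbenium ion to leave the C9 ketone; closest known reaction types are the thiourea-catalysed dearomative Michael addition of 2-naphthols to nitroethylene, the Michael/elimination/Michael (3+3) annulation of 2-nitroallyl esters, and the alkylative dearomatisation–annulation of acylphloroglucinols with α-acetoxymethyl enals.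

**Step 9**
Reactants: 17 the 7-nitro bicycle; 18 3-methylbut-2-en-1-yl acetate (prenyl acetate)
Product: 19 7-nitro-7-prenyl bicycle (prenyl exo, nitro endo)
Conditions: Pd(PPh3)4 (5 mol%), 18 (1.5 equiv), Et3N (2 equiv), THF, 40 °C
Reagents that add atoms: none
Why: Tsuji–Trost allylation of the C7 nitronate (pKa about 9) at the CH2 terminus of the π-prenyl complex gives C-alkylation on the open exo face of ring B, away from the C2–C4 bridge and the aroyl group.

**Step 10**
Reactants: 19 the tertiary nitro compound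
Product: 20 O2-methyl bis-silyl ether of the target (7-endo prenyl)
Conditions: Bu3SnH (5 equiv, 0.5 M), AIBN (0.3 equiv), toluene, 85 °C
Reagents that add atoms: none
Why: radical denitration of a tertiary nitro compound (stannane chain reaction) gives a planar C7 radical that takes hydrogen from Bu3SnH on the open exo face, which places prenyl endo (7S); tin radicals do not isomerise the trisubstituted alkenes.

**Step 11**
Reactants: 20 the O2-methyl bis-silyl ether
Product: 21 target, (1S,5S,7S)-3-(3,4-dihydroxybenzoyl)-5-[(2E)-geranyl]-4-hydroxy-8,8-dimethyl-1,7-bis(3-methylbut-2-enyl)bicyclo[3.3.1]non-3-ene-2,9-dione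
Conditions: LiOH·H2O (10 equiv), 1,4-dioxane/H2O 3:1, 90 °C, argon; 1 M HCl work-up
Reagents that add atoms: lithium hydroxide, [Li+].[OH-]
Why: hydroxide hydrolyses the vinylogous methyl ester by addition–elimination and cleaves both aryl silyl ethers in the same pot; C1 and C5 are quaternary and C7 is not acidic, so no stereocentre is touched.

**Compound list**
1 | 3,5-dimethoxyphenol | COc1cc(O)cc(OC)c1 | starting material
2 | geranyl bromide, (2E)-1-bromo-3,7-dimethylocta-2,6-diene | CC(C)=CCC/C(C)=C/CBr | starting material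
3 | 2-[(2E)-3,7-dimethylocta-2,6-dien-1-yl]-3,5-dimethoxyphenol | CC(C)=CCC/C(C)=C/Cc1c(O)cc(OC)cc1OC | intermediate
4 | 3,4-dihydroxybenzoic acid | OC(=O)c1ccc(O)c(O)c1 | starting material
5 | tert-butyldimethylsilyl 3,4-bis(tert-butyldimethylsilyloxy)benzoate | CC(C)(C)[Si](C)(C)OC(=O)c1ccc(O[Si](C)(C)C(C)(C)C)c(O[Si](C)(C)C(C)(C)C)c1 | intermediate
6 | 3,4-bis(tert-butyldimethylsilyloxy)benzoyl chloride | ClC(=O)c1ccc(O[Si](C)(C)C(C)(C)C)c(O[Si](C)(C)C(C)(C)C)c1 | intermediate
7 | [3,4-bis(tert-butyldimethylsilyloxy)phenyl]{3-[(2E)-geranyl]-2-hydroxy-4,6-dimethoxyphenyl}methanone | CC(C)=CCC/C(C)=C/Cc1c(O)c(C(=O)c2ccc(O[Si](C)(C)C(C)(C)C)c(O[Si](C)(C)C(C)(C)C)c2)c(OC)cc1OC | intermediate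
8 | 3-methylbut-2-en-1-ol (prenol) | CC(C)=CCO | starting material
9 | [3,4-bis(tert-butyldimethylsilyloxy)phenyl]{3-[(2E)-geranyl]-2-hydroxy-4,6-dimethoxy-5-(3-methylbut-2-en-1-yl)phenyl}methanone | CC(C)=CCC/C(C)=C/Cc1c(O)c(C(=O)c2ccc(O[Si](C)(C)C(C)(C)C)c(O[Si](C)(C)C(C)(C)C)c2)c(OC)c(CC=C(C)C)c1OC | intermediate
10 | 2-nitroethanol | OCC[N+](=O)[O-] | starting material
11 | acetone | CC(C)=O | starting material
12 | 3-methyl-2-nitrobutane-1,3-diol (racemic) | CC(C)(O)C(CO)[N+](=O)[O-] | intermediate
13 | 3-hydroxy-3-methyl-2-nitrobutyl methyl carbonate (racemic) | COC(=O)OCC(C(C)(C)O)[N+](=O)[O-] | intermediate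
14 | 2-[3,4-bis(tert-butyldimethylsilyloxy)benzoyl]-6-[(2E)-geranyl]-6-(3-hydroxy-3-methyl-2-nitrobutyl)-3,5-dimethoxy-4-(3-methylbut-2-enyl)cyclohexa-2,4-dien-1-one; quaternary ring carbon (core C5) as in 21, nitro carbon both epimers | CC(C)=CCC/C(C)=C/C[C@]1(CC(C(C)(C)O)[N+](=O)[O-])C(=O)C(C(=O)c2ccc(O[Si](C)(C)C(C)(C)C)c(O[Si](C)(C)C(C)(C)C)c2)=C(OC)C(CC=C(C)C)=C1OC | intermediate (not isolated)
15 | tertiary trifluoroacetate of 14 | CC(C)=CCC/C(C)=C/C[C@]1(CC(C(C)(C)OC(=O)C(F)(F)F)[N+](=O)[O-])C(=O)C(C(=O)c2ccc(O[Si](C)(C)C(C)(C)C)c(O[Si](C)(C)C(C)(C)C)c2)=C(OC)C(CC=C(C)C)=C1OC | intermediate (not isolated)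
16 | 2-[3,4-bis(tert-butyldimethylsilyloxy)benzoyl]-6-[(2E)-geranyl]-3,5-dimethoxy-6-(3-methyl-2-nitrobut-2-enyl)-4-(3-methylbut-2-enyl)cyclohexa-2,4-dien-1-one; core C5 as in 21 | CC(C)=CCC/C(C)=C/C[C@]1(CC(=C(C)C)[N+](=O)[O-])C(=O)C(C(=O)c2ccc(O[Si](C)(C)C(C)(C)C)c(O[Si](C)(C)C(C)(C)C)c2)=C(OC)C(CC=C(C)C)=C1OC | intermediate (not isolated)
17 | 3-[3,4-bis(tert-butyldimethylsilyloxy)benzoyl]-5-[(2E)-geranyl]-2-methoxy-8,8-dimethyl-1-(3-methylbut-2-enyl)-7-nitrobicyclo[3.3.1]non-2-ene-4,9-dione; C1 and C5 as in 21, C7 both epimers | CC(C)=CCC/C(C)=C/C[C@]12CC([N+](=O)[O-])C(C)(C)[C@](CC=C(C)C)(C(OC)=C(C(=O)c3ccc(O[Si](C)(C)C(C)(C)C)c(O[Si](C)(C)C(C)(C)C)c3)C1=O)C2=O | intermediate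
18 | 3-methylbut-2-en-1-yl acetate (prenyl acetate) | CC(C)=CCOC(C)=O | starting material
19 | 7-nitro-7-(3-methylbut-2-enyl) derivative of 17; C7 prenyl exo (away from the C2–C4 bridge), nitro endo; C1 and C5 as in 21 | CC(C)=CCC/C(C)=C/C[C@]12C[C@](CC=C(C)C)([N+](=O)[O-])C(C)(C)[C@](CC=C(C)C)(C(OC)=C(C(=O)c3ccc(O[Si](C)(C)C(C)(C)C)c(O[Si](C)(C)C(C)(C)C)c3)C1=O)C2=O | intermediate
20 | 3-[3,4-bis(tert-butyldimethylsilyloxy)benzoyl]-5-[(2E)-geranyl]-2-methoxy-8,8-dimethyl-1,7-bis(3-methylbut-2-enyl)bicyclo[3.3.1]non-2-ene-4,9-dione; C1, C5, C7 as in 21 (7-endo prenyl) | CC(C)=CCC/C(C)=C/C[C@]12C[C@H](CC=C(C)C)C(C)(C)[C@](CC=C(C)C)(C(OC)=C(C(=O)c3ccc(O[Si](C)(C)C(C)(C)C)c(O[Si](C)(C)C(C)(C)C)c3)C1=O)C2=O | intermediate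
21 | (1S,5S,7S)-3-(3,4-dihydroxybenzoyl)-5-[(2E)-geranyl]-4-hydroxy-8,8-dimethyl-1,7-bis(3-methylbut-2-enyl)bicyclo[3.3.1]non-3-ene-2,9-dione | CC(C)=CCC/C(C)=C/C[C@]12C[C@H](CC=C(C)C)C(C)(C)[C@](CC=C(C)C)(C(=O)C(C(=O)c3ccc(O)c(O)c3)=C1O)C2=O | target

**Step count and risks**
Total: 11 steps. Longest linear sequence: 8 steps (4 → 5 → 6 → 7 → 9 → 17 → 19 → 20 → 21); 7 steps from 1.

Most likely to fail, first: step 8. The in-flask nitroalkene is 2-substituted and hindered, ortho attack must beat para attack, and the neutral enol ether must close onto a tetrasubstituted nitroalkene. Fallback: starting from 9, run the same thiourea-catalysed dearomative Michael addition with parent nitroethylene (freshly generated), the acceptor for which ortho-dearomatisation is established, to give the 2-nitroethyl dienone F1. Then build C8 by a Henry addition of F1 to acetone 11 (cat. tetramethylguanidine, acetone as solvent), which gives 14. From 14 the dehydration/cyclisation half of step 8 is run as a separate operation to reach 17.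

Second: step 9. C-allylation of a nitronate that sits next to the quaternary C8 may be slow or give O-allylation. Fallback: from 17, allylate with the smaller allyl acetate (Pd(PPh3)4, Et3N) to the 7-allyl-7-nitro compound F2. Cross-metathesis of F2 with 2-methylbut-2-ene (second-generation Grubbs catalyst, stopped before the trisubstituted alkenes react) then turns the terminal allyl into prenyl and returns to 19.

Third: step 10. The C7 radical could fragment (β-scission toward C1 or C5) or take hydrogen with imperfect facial selectivity. Fallback: from 17, a Nef reaction (nitronate, then buffered aqueous TiCl3) gives the C7 ketone F3, and Wittig methylenation (Ph3P=CH2) gives the 7-methylene compound F4. Hydroboration of F4 with 9-BBN from the exo face and B-alkyl Suzuki–Miyaura coupling with 1-bromo-2-methylprop-1-ene (PdCl2(dppf), Cs2CO3) install the prenyl group endo and return to 20, bypassing 19.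

**Further compounds**
F1 | step 8 | 2-[3,4-bis(tert-butyldimethylsilyloxy)benzoyl]-6-[(2E)-geranyl]-3,5-dimethoxy-4-(3-methylbut-2-enyl)-6-(2-nitroethyl)cyclohexa-2,4-dien-1-one (quaternary carbon as in 14) | CC(C)=CCC/C(C)=C/C[C@]1(CC[N+](=O)[O-])C(=O)C(C(=O)c2ccc(O[Si](C)(C)C(C)(C)C)c(O[Si](C)(C)C(C)(C)C)c2)=C(OC)C(CC=C(C)C)=C1OC
F2 | step 9 | 7-allyl-7-nitro analogue of 19 (allyl exo, nitro endo) | CC(C)=CCC/C(C)=C/C[C@]12C[C@](CC=C)([N+](=O)[O-])C(C)(C)[C@](CC=C(C)C)(C(OC)=C(C(=O)c3ccc(O[Si](C)(C)C(C)(C)C)c(O[Si](C)(C)C(C)(C)C)c3)C1=O)C2=O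
F3 | step 10 | 7-oxo analogue of 17 (bicyclo[3.3.1]non-2-ene-4,7,9-trione) | CC(C)=CCC/C(C)=C/C[C@]12CC(=O)C(C)(C)[C@](CC=C(C)C)(C(OC)=C(C(=O)c3ccc(O[Si](C)(C)C(C)(C)C)c(O[Si](C)(C)C(C)(C)C)c3)C1=O)C2=O
F4 | step 10 | 7-methylene analogue of 17 | CC(C)=CCC/C(C)=C/C[C@]12CC(=C)C(C)(C)[C@](CC=C(C)C)(C(OC)=C(C(=O)c3ccc(O[Si](C)(C)C(C)(C)C)c(O[Si](C)(C)C(C)(C)C)c3)C1=O)C2=O
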